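The vessel was closed, stirred and held at one temperature, with gas held over a racemate and a single-handed catalyst, and the thing to watch in it was the share of left-handed product among the two products.

in all of them: left-handed substrate 0.26 M; right-handed substrate 0.26 M; gas 24 mM (held)

| charge | catalyst | temperature | remark | time |
|---|---|---|---|---|
| birch | 7.8 mM | 35 °C | run made earlier |  |
| Friday's | 5.2 mM | 35 °C |  | 12 min |
| Thursday's | 5.2 mM | 50 °C |  | 12 min |
| Saturday's | 5.2 mM | 20 °C |  | 12 min |

birch run (percent of the left-handed substrate and right-handed substrate together charged)

| time / min | left-handed product / % | right-handed product / % |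
|---|---|---|
| 0.250 | 5.0 | 1.9 |
| 0.417 | 7.8 | 3.6 |
| 0.667 | 10.0 | 4.5 |
| 1.00 | 12.4 | 6.0 |
| 1.50 | 16.5 | 8.8 |
| 2.50 | 21.3 | 12.4 |
| 4.00 | 27.4 | 18.7 |

(readings scatter by 0.5 percentage points)

- catalyst is single-handed; left-handed substrate and right-handed substrate are mirror images of each other, charged as a racemate, each of them at the stated concentration
- at the start none of coupling partner is dissolved
- on the list of suspects stand: coupling partner + catalyst + right-handed substrate -> catalyst + right-handed product; coupling partner + catalyst + left-handed substrate -> catalyst + left-handed product; gas <-> coupling partner; left-handed product <-> right-handed product; catalyst <-> dormant form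
- the earlier runs do not show what temperature does; that part of a forecast is a guess
- no earlier run changes the charge of catalyst; that part of a forecast is a guess

1. the flask that comes out highest in share of left-handed product in all that became left-handed product or right-handed product, or "all alike" when all lie within 1.5 percentage points (Friday's / Thursday's / Saturday's / all alike)
2. share of left-handed product in all that became left-handed product or right-handed product, Friday's
3. share of left-handed product in all that became left-handed product or right-handed product, Thursday's
4. share of left-handed product in all that became left-handed product or right-handed product, Saturday's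

Friday's flask looks nearly the same as the birch run. It has the same substrates and the same 35 °C, and c(coupling partner) is fed from gas held at the same 24 mM. It differs in c(catalyst), 5.2 mM against 7.8 mM, and in being read at 12 min rather than 4.00 min. So I took c(catalyst) as the concentration to compare. With c(coupling partner) alike in the two flasks, I treated each substrate as decaying pseudo-first-order, with a rate constant proportional to c(catalyst).

Multiplying c(catalyst) by the time gives Friday's 62.4 mM·min, and this product is what I call the catalyst dose. The last birch reading stood at 31.2 mM·min, so Friday's carries twice that dose.

In the birch readings the share fell from 72.5 % at 0.250 min to 59.4 % at 4.00 min, and left-handed product came first, read at 2.63 times the right-handed at the earliest reading. Friday's should match the birch dose at 6.00 min and then go on, so I expected its share well below 59.4 %. That is an expectation of direction, not a value. Thursday's and Saturday's carry the same dose as Friday's, so the dose does not separate them, and temperature stays a guess.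

The forecast went further. It named Saturday's highest, with 52.5 % for Friday's, 50.5 % for Thursday's and 62 % for Saturday's, holding that “the products are interconverting”.

The flasks gave Saturday's highest, with 52.0 % for Friday's, 49.3 % for Thursday's and 61.6 % for Saturday's.

    coupling partner + catalyst + right-handed substrate → catalyst + right-handed product (k = 26.1 M⁻² s⁻¹, Ea = 38.0 kJ mol⁻¹)
    coupling partner + catalyst + left-handed substrate → catalyst + left-handed product (k = 70.8 M⁻² s⁻¹, Ea = 44.0 kJ mol⁻¹)
    gas ⇌ coupling partner, rate k3*(csat - [coupling partner]) (kL = 0.761 s⁻¹)
    left-handed product ⇌ right-handed product (k = 0.00183 s⁻¹, Ea = 83.0 kJ mol⁻¹)
    catalyst ⇌ dormant form (K = 2.70, k = 0.0452 s⁻¹, Ea = 88.0 kJ mol⁻¹, ΔH = −52.0 kJ mol⁻¹)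
    (constants at 35 °C)

At 6.00 min, when Friday's dose had reached the 31.2 mM·min of the last birch reading, its two products together held 44.3 %, against the 46.1 % read in the birch run at 4.00 min. Saturday's, with the dose 62.4 mM·min at 20 °C, ended with 26.1 % left-handed substrate and 13.7 % right-handed product. Its neighbour, charged with 0.021 M of catalyst, took 252 mM·min over the same 12 min, which is 4.04 times Saturday's dose. That neighbour ended with 4.01 % left-handed substrate and 35.3 % right-handed product, and its share came to 55.0 %, still above Friday's 52.0 %.

(The readings were computed with constants of no real substance.)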